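- In a one-step world, where substrate meets reagent and nothing else happens, the substrate balance reads ln(c(substrate) charged / c(substrate) left) = D. I call D the reagent dose: the formation constant times the time integral of c(reagent in the reaction phase).

substrate 0.17 M; reagent in the second phase 1.20 equiv; protic impurity 0.0170 M; time 3.0 h; volume of the second phase over the first 0.25

    reagent in the reaction phase ⇌ reagent in the second phase, rate k1*([reagent in the reaction phase] - [reagent in the second phase]/K1) per volume of the first phase (K1 = 1.2, k1 = 7.5 × 10⁻⁵ s⁻¹)
    substrate + reagent in the reaction phase → target (k2 = 3.2 × 10⁻⁴ M⁻¹ s⁻¹)
    reagent in the reaction phase + target → over-reacted product (k3 = 2.5 × 10⁻⁴ M⁻¹ s⁻¹)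
    substrate → decomposition product (k4 = 7.2 × 10⁻⁸ s⁻¹)
    reagent in the reaction phase + protic impurity → quenched reagent (k5 = 9.8 × 10⁻⁴ M⁻¹ s⁻¹)

- in the second phase: reagent in the second phase; everything else is in the first
- charges count per volume of the first phase; a concentration in a rate is the amount of a species over the volume of its own phase; every rate counts per litre of the first phase
- run time (flask): 3.0 h

1. the target standing at 3.0 h, as a percentage of the substrate charged
2. the change that raises the amount of target at 3.0 h, in percent of the substrate charged most ("none" if none brings more than 2 percentage points) (south-east / west / none)
3. amount of target at 3.0 h, in percent of the substrate charged, after west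

- south-east: doubling the transfer coefficient of step 1, all else as stated
- west: doubling the amount of reagent in the second phase, all else as stated

- By charge the substrate is the limiting reagent, with 0.17 M, less than the 0.204 M of reagent in the second phase, and its decomposition makes no difference. Target forms and over-reacts under the same dose, so with r = 0.781, the over-reaction constant over the formation constant, the target share is (e^(−rD) − e^(−D))/(1 − r).
- My ceiling flask consumes no reagent. Its reaction phase fills towards 0.157 M with time constant 0.855 h, which gives D = 0.392 and 27.7% target.
- My floor flask holds the reagent sinks at their charged strength, 0.256 h⁻¹, throughout. The real sinks must be weaker, because over-reaction is slower than formation and substrate plus target cannot exceed the charge. The two-phase balance then has a slow rate 0.186 h⁻¹ and a fast rate 1.24 h⁻¹, giving the floor dose D = 0.304 and 23.2% target.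
- I commit to the lower edge: the floor dose takes 26.2% of the substrate, less than it leaves, so I expect the real sinks nearer their charged strength than zero.
- West doubles both doses, giving 35.4% to 39.1% target. South-east halves the time constant and lifts the ceiling to 30.8%, below west's floor, so I choose west.
- The forecast gives 23.5%, west and 36%, reasoning that “Transfer takes about an hour to relax and the reagent then sits mostly in the reaction phase”.
- The simulation gives 23.5%, west and 35.9%; west gains 12 percentage points, more than the 2.9 points of south-east.
- This flask's 73.3% of substrate reads as a dose of 0.311, beside the floor of 0.304. The neighbour flask charged with 0.043 M of protic impurity has sinks at charged strength of 0.348 h⁻¹, rates of 0.246 h⁻¹ and 1.27 h⁻¹, a floor dose of 0.279 and a floor target of 21.8%. That neighbour flask reads 74.7% substrate, a dose of 0.292, and stands at 22.4% target.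

Its constants were set for the occasion; the rest is arithmetic.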